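The trienone is cut between the ketone carbon and C2 of the side chain. A fully elaborated pyridone-3-carbaldehyde and a chiral (3E,5E)-dienyne are joined by rhodium-catalysed alkyne hydroacylation: in one operation the formyl C–H bond adds across the terminal alkyne, which forms the ketone–C2 bond, creates the 2E alkene and completes the triene with no activating group on either partner. The step exploits the free C4 hydroxyl of the pyridone ring next to the acyl-bearing C3, a salicylaldehyde-like O–H/C–H pair that chelates rhodium. The precursors are a 3-formyl-4-hydroxy-2-pyridone with N–O–SEM protection and a TBS-protected dienyne carrying the C8 stereocentre.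

Key step: step 11

Remark on the chemistry: the target is read as the cis-1,4-diol (both cyclohexane hydroxyls on one face, the pyridone trans to the secondary hydroxyl) with 8R configuration in the side chain.
Assumption: diethyl [3-(trimethylsilyl)prop-2-yn-1-yl]phosphonate is taken as a purchasable reagent (otherwise one Arbuzov step from 3-bromo-1-(trimethylsilyl)propyne).

**Side chain (steps 1–4)**

Step 1
Reactants: 1 butanal
Product: 3 (R,E)-4-(hydroxymethyl)-N-methoxy-N-methylhex-2-enamide, via (S)-2-(hydroxymethyl)butanal 2 (not isolated)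
Conditions: (R)-α,α-diphenylprolinol TMS ether (10 mol %), aq. CH2O (37 %), pH 7 phosphate buffer, toluene, rt; then Ph3P=CHC(O)N(OMe)Me, CH2Cl2, rt
Reagents that add atoms: formaldehyde C=O; N-methoxy-N-methyl-2-(triphenylphosphoranylidene)acetamide CON(C)C(=O)C=P(c1ccccc1)(c1ccccc1)c1ccccc1
Why: Organocatalytic enamine α-hydroxymethylation, in which the E-enamine of 1 with the (R)-diarylprolinol silyl ether is attacked by formaldehyde on the face away from the diphenyl(silyloxy)methyl group and so sets the (S)-aldehyde centre (the later C8), followed at once by an E-selective Wittig olefination with the stabilised ylide that traps the configurationally labile aldehyde.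

Step 2
Reactants: 3 (R,E)-4-(hydroxymethyl)-N-methoxy-N-methylhex-2-enamide
Product: 4 (R,E)-4-{[(tert-butyldimethylsilyl)oxy]methyl}-N-methoxy-N-methylhex-2-enamide
Conditions: TBSCl, imidazole, CH2Cl2, 0 °C → rt
Reagents that add atoms: tert-butyldimethylsilyl chloride CC(C)(C)[Si](C)(C)Cl
Why: Standard silylation of the only free (primary) hydroxyl, which masks it before the hydride and carbanion steps.

Step 3
Reactants: 4 (R,E)-4-{[(tert-butyldimethylsilyl)oxy]methyl}-N-methoxy-N-methylhex-2-enamide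
Product: 5 (R,E)-4-{[(tert-butyldimethylsilyl)oxy]methyl}hex-2-enal
Conditions: DIBAL-H, THF, −78 °C; aq. Rochelle salt
Reagents that add atoms: none
Why: Weinreb amide reduction stops at the chelated aluminium hemiaminal, which releases the enal only on work-up, so neither over-reduction nor loss of the E geometry is expected.

Step 4
Reactants: 5 (R,E)-4-{[(tert-butyldimethylsilyl)oxy]methyl}hex-2-enal
Product: 7 (R,3E,5E)-7-{[(tert-butyldimethylsilyl)oxy]methyl}nona-3,5-dien-1-yne, via TMS-dienyne 6 (not isolated)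
Conditions: (EtO)2P(O)CH2C≡CTMS, LiHMDS, THF, −78 → 0 °C; then K2CO3 (cat.), MeOH, rt
Reagents that add atoms: diethyl [3-(trimethylsilyl)prop-2-yn-1-yl]phosphonate CCOP(=O)(CC#C[Si](C)(C)C)OCC
Why: Horner–Wadsworth–Emmons olefination with the lithiated propargylic phosphonate is E-selective for the new C=C bond, and methanolic carbonate then removes the alkynyl TMS group in the same flask while the TBS ether stays.

**Pyridone (steps 5–10)**

Step 5
Reactants: 8 5-bromo-2,4-dichloropyridine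
Product: 9 2,4-bis(benzyloxy)-5-bromopyridine
Conditions: BnOH, NaH, THF/DMF, 0 → 70 °C
Reagents that add atoms: benzyl alcohol OCc1ccccc1
Why: Double SNAr, since both chlorides sit on positions activated by the ring nitrogen (C4 first, then C2) whereas the C5 bromide is not activated and is kept.

Step 6
Reactants: 9 2,4-bis(benzyloxy)-5-bromopyridine; 10 4-[(tert-butyldimethylsilyl)oxy]cyclohexan-1-one
Product: 12 cis-1-[4,6-bis(benzyloxy)pyridin-3-yl]-4-[(tert-butyldimethylsilyl)oxy]cyclohexan-1-ol, via aryllithium 11 (not isolated)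
Conditions: n-BuLi, THF, −78 °C; then 10, −78 → −40 °C; aq. NH4Cl
Reagents that add atoms: none
Why: Bromine–lithium exchange at −78 °C outruns deprotonation, and 1,2-addition of the bulky aryllithium along the equatorial trajectory of the chair with equatorial OTBS should place the new hydroxyl axial and thus cis to the silyloxy group (control by the ring conformation).

Step 7
Reactants: 12 cis-1-[4,6-bis(benzyloxy)pyridin-3-yl]-4-[(tert-butyldimethylsilyl)oxy]cyclohexan-1-ol
Product: 13 2,4-bis(benzyloxy)-5-[cis-4-{[tert-butyl(dimethyl)silyl]oxy}-1-hydroxycyclohexyl]pyridine 1-oxide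
Conditions: mCPBA, CH2Cl2, 0 °C → rt
Reagents that add atoms: 3-chloroperoxybenzoic acid OOC(=O)c1cccc(Cl)c1
Why: Peracid N-oxidation of the electron-rich 2,4-dialkoxypyridine nitrogen, with no other peracid-sensitive group in 12.

Step 8
Reactants: 13 2,4-bis(benzyloxy)-5-[cis-4-{[tert-butyl(dimethyl)silyl]oxy}-1-hydroxycyclohexyl]pyridine 1-oxide
Product: 15 4-(benzyloxy)-5-[cis-4-{[tert-butyl(dimethyl)silyl]oxy}-1-hydroxycyclohexyl]-1-{[2-(trimethylsilyl)ethoxy]methoxy}pyridin-2(1H)-one, via N-alkoxypyridinium chloride 14 (not isolated)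
Conditions: SEMCl, CH2Cl2, 0 °C → rt
Reagents that add atoms: 2-(trimethylsilyl)ethoxymethyl chloride C[Si](C)(C)CCOCCl
Why: Hilbert–Johnson-type O-alkylation/dealkylation of a 2-alkoxypyridine N-oxide, in which the N-oxide oxygen is alkylated by the chloromethyl ether and chloride then removes the benzyl group from the 2-alkoxypyridinium oxygen by SN2, so that the N–O–SEM pyridone forms and O2 is told apart from O4.

Step 9
Reactants: 15 4-(benzyloxy)-5-[cis-4-{[tert-butyl(dimethyl)silyl]oxy}-1-hydroxycyclohexyl]-1-{[2-(trimethylsilyl)ethoxy]methoxy}pyridin-2(1H)-one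
Product: 16 5-[cis-4-{[tert-butyl(dimethyl)silyl]oxy}-1-hydroxycyclohexyl]-4-hydroxy-1-{[2-(trimethylsilyl)ethoxy]methoxy}pyridin-2(1H)-one
Conditions: H2 (1 atm), 10 % Pd/C, EtOAc, rt
Reagents that add atoms: none
Why: Hydrogenolysis of the remaining benzyl ether under neutral conditions, which the N–O bond of an N-alkoxypyridone and the tertiary carbinol should survive on short exposure.

Step 10
Reactants: 16 5-[cis-4-{[tert-butyl(dimethyl)silyl]oxy}-1-hydroxycyclohexyl]-4-hydroxy-1-{[2-(trimethylsilyl)ethoxy]methoxy}pyridin-2(1H)-one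
Product: 18 5-[cis-4-{[tert-butyl(dimethyl)silyl]oxy}-1-hydroxycyclohexyl]-4-hydroxy-2-oxo-1-{[2-(trimethylsilyl)ethoxy]methoxy}-1,2-dihydropyridine-3-carbaldehyde, via dimethylaminomethylene dione 17 (not isolated)
Conditions: t-BuOCH(NMe2)2, toluene, rt → 50 °C; then LiOH, THF/H2O, 0 °C; 1 M HCl to pH 4
Reagents that add atoms: tert-butoxybis(dimethylamino)methane (Bredereck's reagent) CN(C)C(OC(C)(C)C)N(C)C; water O
Why: Aminomethylenation of a 1,3-dicarbonyl equivalent at C3, the only free enolic carbon of the 4-hydroxy-2-pyridone, followed by hydroxide exchange of the dimethylamino group, which leaves the chelated 3-formyl-4-hydroxy tautomer.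

**Union and deprotection (steps 11–12)**

Step 11
Reactants: 18 5-[cis-4-{[tert-butyl(dimethyl)silyl]oxy}-1-hydroxycyclohexyl]-4-hydroxy-2-oxo-1-{[2-(trimethylsilyl)ethoxy]methoxy}-1,2-dihydropyridine-3-carbaldehyde; 7 (R,3E,5E)-7-{[(tert-butyldimethylsilyl)oxy]methyl}nona-3,5-dien-1-yne
Product: 19 5-[cis-4-{[tert-butyl(dimethyl)silyl]oxy}-1-hydroxycyclohexyl]-3-[(2E,4E,6E,8R)-8-{[(tert-butyldimethylsilyl)oxy]methyl}deca-2,4,6-trienoyl]-4-hydroxy-1-{[2-(trimethylsilyl)ethoxy]methoxy}pyridin-2(1H)-one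
Conditions: [RhCl(cod)]2 (5 mol %), dppf (10 mol %), Na2CO3 (20 mol %), 7 (1.3 equiv), toluene, 80 °C
Reagents that add atoms: none
Why: Carbonate deprotonates the acidic C4–OH of 18, the O-bound rhodium(I) inserts into the neighbouring C3 formyl C–H bond to give a five-membered O,C-chelated acyl(hydrido)rhodium(III) species, the terminal alkyne of 7 inserts into Rh–H with syn delivery of hydride to the internal carbon, and C–C reductive elimination forms the ketone–C2 bond and returns Rh(I). The closest known reaction type is the rhodium-catalysed chelation-assisted intermolecular hydroacylation of alkynes with salicylaldehydes, of which the 3-formyl-4-hydroxy-2-pyridone is a direct heterocyclic analogue. No ring is closed and no stereocentre is formed; the new C2=C3 alkene should be E because acyl and hydrogen add to the same side of the alkyne, and the C8 centre and the two E alkenes of 7 are not touched. The step needs linear regioselectivity, reaction at the alkyne in preference to the diene, and no decarbonylation: the unsubstituted alkyne terminus directs rhodium to C2, the alkyne should insert faster than the 1,2-disubstituted alkenes, and the C4–O chelate holds the acyl group on the metal so that CO extrusion is disfavoured. The SEM group keeps the N–O oxygen from competing as a ligand, and the silyl ethers and the free tertiary alcohol are inert to these neutral conditions.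

Step 12
Reactants: 19 5-[cis-4-{[tert-butyl(dimethyl)silyl]oxy}-1-hydroxycyclohexyl]-3-[(2E,4E,6E,8R)-8-{[(tert-butyldimethylsilyl)oxy]methyl}deca-2,4,6-trienoyl]-4-hydroxy-1-{[2-(trimethylsilyl)ethoxy]methoxy}pyridin-2(1H)-one
Product: 20 5-(cis-1,4-dihydroxycyclohexyl)-1,4-dihydroxy-3-[(2E,4E,6E,8R)-8-(hydroxymethyl)deca-2,4,6-trienoyl]pyridin-2(1H)-one
Conditions: TBAF, AcOH, THF, 0 °C → rt; pH 4 buffer work-up
Reagents that add atoms: none
Why: Fluoride-mediated global desilylation cleaves both TBS ethers and the N–O–SEM acetal (attack at silicon, then loss of ethylene and formaldehyde, eased by the good N-oxide-type leaving group), while the acetic acid buffer spares the trienone and the tertiary carbinol from strong base or acid.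

**Compound list**

1 | butanal | CCCC=O | starting material
2 | (S)-2-(hydroxymethyl)butanal | CC[C@H](C=O)CO | intermediate (not isolated)
3 | (R,E)-4-(hydroxymethyl)-N-methoxy-N-methylhex-2-enamide | CC[C@H](/C=C/C(=O)N(C)OC)CO | intermediate
4 | (R,E)-4-{[(tert-butyldimethylsilyl)oxy]methyl}-N-methoxy-N-methylhex-2-enamide | CC[C@H](/C=C/C(=O)N(C)OC)CO[Si](C)(C)C(C)(C)C | intermediate
5 | (R,E)-4-{[(tert-butyldimethylsilyl)oxy]methyl}hex-2-enal | CC[C@H](/C=C/C=O)CO[Si](C)(C)C(C)(C)C | intermediate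
6 | (R,3E,5E)-7-{[(tert-butyldimethylsilyl)oxy]methyl}-1-(trimethylsilyl)nona-3,5-dien-1-yne | CC[C@H](/C=C/C=C/C#C[Si](C)(C)C)CO[Si](C)(C)C(C)(C)C | intermediate (not isolated)
7 | (R,3E,5E)-7-{[(tert-butyldimethylsilyl)oxy]methyl}nona-3,5-dien-1-yne | CC[C@H](/C=C/C=C/C#C)CO[Si](C)(C)C(C)(C)C | intermediate
8 | 5-bromo-2,4-dichloropyridine | Clc1cc(Cl)c(Br)cn1 | starting material
9 | 2,4-bis(benzyloxy)-5-bromopyridine | Brc1cnc(OCc2ccccc2)cc1OCc1ccccc1 | intermediate
10 | 4-[(tert-butyldimethylsilyl)oxy]cyclohexan-1-one | O=C1CCC(O[Si](C)(C)C(C)(C)C)CC1 | starting material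
11 | [4,6-bis(benzyloxy)pyridin-3-yl]lithium | [Li]c1cnc(OCc2ccccc2)cc1OCc1ccccc1 | intermediate (not isolated)
12 | cis-1-[4,6-bis(benzyloxy)pyridin-3-yl]-4-[(tert-butyldimethylsilyl)oxy]cyclohexan-1-ol (1-OH and 4-OTBS on the same face) | c1(OCc2ccccc2)cc(OCc2ccccc2)c([C@]2(O)CC[C@@H](O[Si](C)(C)C(C)(C)C)CC2)cn1 | intermediate
13 | 2,4-bis(benzyloxy)-5-[cis-4-{[tert-butyl(dimethyl)silyl]oxy}-1-hydroxycyclohexyl]pyridine 1-oxide | c1(OCc2ccccc2)cc(OCc2ccccc2)c([C@]2(O)CC[C@@H](O[Si](C)(C)C(C)(C)C)CC2)c[n+]1[O-] | intermediate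
14 | 2,4-bis(benzyloxy)-5-[cis-4-{[tert-butyl(dimethyl)silyl]oxy}-1-hydroxycyclohexyl]-1-{[2-(trimethylsilyl)ethoxy]methoxy}pyridin-1-ium chloride | c1(OCc2ccccc2)cc(OCc2ccccc2)c([C@]2(O)CC[C@@H](O[Si](C)(C)C(C)(C)C)CC2)c[n+]1OCOCC[Si](C)(C)C.[Cl-] | intermediate (not isolated)
15 | 4-(benzyloxy)-5-[cis-4-{[tert-butyl(dimethyl)silyl]oxy}-1-hydroxycyclohexyl]-1-{[2-(trimethylsilyl)ethoxy]methoxy}pyridin-2(1H)-one | O=c1cc(OCc2ccccc2)c([C@]2(O)CC[C@@H](O[Si](C)(C)C(C)(C)C)CC2)cn1OCOCC[Si](C)(C)C | intermediate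
16 | 5-[cis-4-{[tert-butyl(dimethyl)silyl]oxy}-1-hydroxycyclohexyl]-4-hydroxy-1-{[2-(trimethylsilyl)ethoxy]methoxy}pyridin-2(1H)-one | O=c1cc(O)c([C@]2(O)CC[C@@H](O[Si](C)(C)C(C)(C)C)CC2)cn1OCOCC[Si](C)(C)C | intermediate
17 | 5-[cis-4-{[tert-butyl(dimethyl)silyl]oxy}-1-hydroxycyclohexyl]-3-[(dimethylamino)methylene]-1-{[2-(trimethylsilyl)ethoxy]methoxy}pyridine-2,4(1H,3H)-dione | O=C1C(=CN(C)C)C(=O)C([C@]2(O)CC[C@@H](O[Si](C)(C)C(C)(C)C)CC2)=CN1OCOCC[Si](C)(C)C | intermediate (not isolated)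
18 | 5-[cis-4-{[tert-butyl(dimethyl)silyl]oxy}-1-hydroxycyclohexyl]-4-hydroxy-2-oxo-1-{[2-(trimethylsilyl)ethoxy]methoxy}-1,2-dihydropyridine-3-carbaldehyde | O=Cc1c(O)c([C@]2(O)CC[C@@H](O[Si](C)(C)C(C)(C)C)CC2)cn(OCOCC[Si](C)(C)C)c1=O | intermediate
19 | 5-[cis-4-{[tert-butyl(dimethyl)silyl]oxy}-1-hydroxycyclohexyl]-3-[(2E,4E,6E,8R)-8-{[(tert-butyldimethylsilyl)oxy]methyl}deca-2,4,6-trienoyl]-4-hydroxy-1-{[2-(trimethylsilyl)ethoxy]methoxy}pyridin-2(1H)-one | CC[C@H](/C=C/C=C/C=C/C(=O)c1c(O)c([C@]2(O)CC[C@@H](O[Si](C)(C)C(C)(C)C)CC2)cn(OCOCC[Si](C)(C)C)c1=O)CO[Si](C)(C)C(C)(C)C | intermediate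
20 | 5-(cis-1,4-dihydroxycyclohexyl)-1,4-dihydroxy-3-[(2E,4E,6E,8R)-8-(hydroxymethyl)deca-2,4,6-trienoyl]pyridin-2(1H)-one | CC[C@H](/C=C/C=C/C=C/C(=O)c1c(O)c([C@]2(O)CC[C@@H](O)CC2)cn(O)c1=O)CO | target

**Step count and risks**

Total step count: 12. Longest linear sequence: 8 steps (steps 5–12, from 8 to 20); the side-chain branch (steps 1–4) joins at step 11.

Steps most likely to fail:

Step 11. Alkyne insertion with the opposite regiochemistry (branched enone), decarbonylation of the acylrhodium hydride, oligomerisation of the terminal alkyne or tight binding of rhodium by the tricarbonyl-like pyridone may outrun the desired coupling. The fallback forms the same bond by carbonyl addition and oxidation; it sets out from 18 and 7 and returns to the route at 20. Aldehyde 18 is capped at O4 (SEMCl, i-Pr2NEt, CH2Cl2, 0 °C) to give 5-[cis-4-(TBSO)-1-hydroxycyclohexyl]-2-oxo-1,4-bis{[2-(trimethylsilyl)ethoxy]methoxy}-1,2-dihydropyridine-3-carbaldehyde F1. Dienyne 7 is hydrozirconated (Cp2Zr(H)Cl, CH2Cl2, rt) to the (1E,3E,5E)-trienylzirconocene chloride F2, which is transmetalated with Me2Zn (−65 °C) to the trienyl(methyl)zinc F3 and added to F1 (0 °C; aq. NH4Cl) to give the secondary trienyl carbinol F4 (both carbinol epimers serve). Dess–Martin oxidation (CH2Cl2, NaHCO3, 0 °C) gives the 4-O-SEM trienone F5, which under the conditions of step 12 should lose all silicon-based groups and give 20.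

Step 8. O-Alkylation of the hindered N-oxide may be slow, so that the chloromethyl ether is consumed at the tertiary hydroxyl or the pyridinium salt reverts instead of losing benzyl chloride. The fallback separates the events and sets out from 13 to return at 15. Acetyl chloride (CH2Cl2, 0 °C) should give, through 1-acetoxy-2,4-bis(benzyloxy)pyridinium chloride F6, the 1-acetoxy-4-(benzyloxy)pyridin-2(1H)-one F7. Methanolysis (K2CO3, MeOH, 0 °C) frees 4-(benzyloxy)-1-hydroxypyridin-2(1H)-one F8, whose acidic N–OH alone is alkylated by SEMCl/i-Pr2NEt (CH2Cl2, 0 °C) to give 15.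

Step 6. Poor facial selectivity is possible if the conformer of 10 with an axial silyloxy group reacts competitively, which would erode the cis relationship of the two oxygens. The fallback sets the secondary carbinol by reduction instead; it sets out from 9 and returns at 12. Aryllithium 11, generated as before, is added to 1,4-dioxaspiro[4.5]decan-8-one to give ketal carbinol F9. The ketal is hydrolysed (PPTS, acetone/H2O, 50 °C) to 4-aryl-4-hydroxycyclohexanone F10. NaBH4 (MeOH, −20 °C) should attack axially on the chair with equatorial aryl group and give the cis-1,4-diol F11, and silylation of the secondary hydroxyl (TBSCl, imidazole, CH2Cl2) gives 12.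

Further compounds
F1 | step 11 | 5-[cis-4-{[tert-butyl(dimethyl)silyl]oxy}-1-hydroxycyclohexyl]-2-oxo-1,4-bis{[2-(trimethylsilyl)ethoxy]methoxy}-1,2-dihydropyridine-3-carbaldehyde | O=Cc1c(OCOCC[Si](C)(C)C)c([C@]2(O)CC[C@@H](O[Si](C)(C)C(C)(C)C)CC2)cn(OCOCC[Si](C)(C)C)c1=O
F2 | step 11 | chloro[(1E,3E,5E,7R)-7-{[(tert-butyldimethylsilyl)oxy]methyl}nona-1,3,5-trien-1-yl]zirconocene | CC[C@H](/C=C/C=C/C=C/[Zr](Cl)(C1C=CC=C1)C1C=CC=C1)CO[Si](C)(C)C(C)(C)C
F3 | step 11 | methyl[(1E,3E,5E,7R)-7-{[(tert-butyldimethylsilyl)oxy]methyl}nona-1,3,5-trien-1-yl]zinc | CC[C@H](/C=C/C=C/C=C/[Zn]C)CO[Si](C)(C)C(C)(C)C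
F4 | step 11 | 5-[cis-4-{[tert-butyl(dimethyl)silyl]oxy}-1-hydroxycyclohexyl]-3-[(2E,4E,6E,8R)-8-{[(tert-butyldimethylsilyl)oxy]methyl}-1-hydroxydeca-2,4,6-trien-1-yl]-1,4-bis{[2-(trimethylsilyl)ethoxy]methoxy}pyridin-2(1H)-one (carbinol epimers) | CC[C@H](/C=C/C=C/C=C/C(O)c1c(OCOCC[Si](C)(C)C)c([C@]2(O)CC[C@@H](O[Si](C)(C)C(C)(C)C)CC2)cn(OCOCC[Si](C)(C)C)c1=O)CO[Si](C)(C)C(C)(C)C
F5 | step 11 | 5-[cis-4-{[tert-butyl(dimethyl)silyl]oxy}-1-hydroxycyclohexyl]-3-[(2E,4E,6E,8R)-8-{[(tert-butyldimethylsilyl)oxy]methyl}deca-2,4,6-trienoyl]-1,4-bis{[2-(trimethylsilyl)ethoxy]methoxy}pyridin-2(1H)-one | CC[C@H](/C=C/C=C/C=C/C(=O)c1c(OCOCC[Si](C)(C)C)c([C@]2(O)CC[C@@H](O[Si](C)(C)C(C)(C)C)CC2)cn(OCOCC[Si](C)(C)C)c1=O)CO[Si](C)(C)C(C)(C)C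
F6 | step 8 | 1-acetoxy-2,4-bis(benzyloxy)-5-[cis-4-{[tert-butyl(dimethyl)silyl]oxy}-1-hydroxycyclohexyl]pyridin-1-ium chloride | c1(OCc2ccccc2)cc(OCc2ccccc2)c([C@]2(O)CC[C@@H](O[Si](C)(C)C(C)(C)C)CC2)c[n+]1OC(C)=O.[Cl-]
F7 | step 8 | 4-(benzyloxy)-5-[cis-4-{[tert-butyl(dimethyl)silyl]oxy}-1-hydroxycyclohexyl]-2-oxopyridin-1(2H)-yl acetate | O=c1cc(OCc2ccccc2)c([C@]2(O)CC[C@@H](O[Si](C)(C)C(C)(C)C)CC2)cn1OC(C)=O
F8 | step 8 | 4-(benzyloxy)-5-[cis-4-{[tert-butyl(dimethyl)silyl]oxy}-1-hydroxycyclohexyl]-1-hydroxypyridin-2(1H)-one | O=c1cc(OCc2ccccc2)c([C@]2(O)CC[C@@H](O[Si](C)(C)C(C)(C)C)CC2)cn1O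
F9 | step 6 | 8-[4,6-bis(benzyloxy)pyridin-3-yl]-1,4-dioxaspiro[4.5]decan-8-ol | c1(OCc2ccccc2)cc(OCc2ccccc2)c(C2(O)CCC3(CC2)OCCO3)cn1
F10 | step 6 | 4-[4,6-bis(benzyloxy)pyridin-3-yl]-4-hydroxycyclohexan-1-one | c1(OCc2ccccc2)cc(OCc2ccccc2)c(C2(O)CCC(=O)CC2)cn1
F11 | step 6 | cis-1-[4,6-bis(benzyloxy)pyridin-3-yl]cyclohexane-1,4-diol (both hydroxyls on the same face) | c1(OCc2ccccc2)cc(OCc2ccccc2)c([C@]2(O)CC[C@@H](O)CC2)cn1
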